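**Plan**
- Retrosynthetic cuts, in order: the seven benzyl ethers and the O7–galloyl ester; the C3 carbinol back to a flavan-3-one; the C3 ketone back to a C4 ketone (a 3-methoxyflavanone); O1–C8a and C2–C3 together, giving a 2-fluoroaryl methoxymethyl ketone and 3,4,5-tris(benzyloxy)benzaldehyde; finally C4–C4a (aryllithium plus Weinreb amide).
- Enabling feature: C4 lies between C3 and C4a. One carbonyl parked at C4 acidifies C3–H and, through C4a, makes the ortho carbon C8a electrophilic. O5 and O7 of ring A are meta to C8a and do not oppose the substitution.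
- Forward order: ring A is dressed first. O7 comes from the phenol of 3,5-difluorophenol, O5 from benzyl alcohol and O1 later from the aldehyde, so O7 is unique from step 1. Ring C closes in step 4 with ring B attached, the helper carbonyl is moved from C4 to C3 in step 5, and the gallate goes on O7 last.
- Stereochemistry: both centres come from one catalyst-controlled event, the dynamic kinetic resolution hydrogenation of the configurationally labile flavan-3-one (step 6). Only neutral or weakly basic steps follow.

Key step: step 4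

Assumption: 7 and 15 are taken as catalogue compounds; (±) compounds are drawn as one enantiomer; the catalyst antipode in step 6 is assigned by analogy with 2-substituted cyclohexanones and would be exchanged for its mirror image if the sense proved opposite.

Step 1
Reactants: 1 3,5-difluorophenol
Product: 2 1-(allyloxy)-3,5-difluorobenzene
Conditions: allyl bromide, K2CO3, acetone, reflux
Reagents that add atoms: allyl bromide (C=CCBr)
Why: Williamson ether synthesis on the only hydroxyl group, so the future O7 carries from the outset a group that zerovalent palladium can remove beside benzyl ethers.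

Step 2
Reactants: 2 1-(allyloxy)-3,5-difluorobenzene; 3 N,2-dimethoxy-N-methylacetamide
Product: 5 1-[4-(allyloxy)-2,6-difluorophenyl]-2-methoxyethan-1-one, via aryllithium 4 (not isolated)
Conditions: LiN(iPr)2, THF, −78 °C; 3, −78 °C; 1 M HCl quench
Reagents that add atoms: none
Why: Directed ortho-metalation removes the most acidic C–H, flanked by both fluorines (the future C4a), and the Weinreb ketone synthesis stops at the ketone, the cold bath keeping the aryllithium from losing LiF.

Step 3
Reactants: 5 1-[4-(allyloxy)-2,6-difluorophenyl]-2-methoxyethan-1-one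
Product: 6 1-[4-(allyloxy)-2-(benzyloxy)-6-fluorophenyl]-2-methoxyethan-1-one
Conditions: BnOH (1.0 equiv), Cs2CO3, DMF, 40 °C
Reagents that add atoms: benzyl alcohol (OCc1ccccc1)
Why: SNAr (addition–elimination) at a fluorine ortho to the ketone, where the two fluorines are equivalent so that mono-substitution can give only one regioisomer, and one equivalent of alcohol limits double exchange; this oxygen becomes O5.

Step 4
Reactants: 6 1-[4-(allyloxy)-2-(benzyloxy)-6-fluorophenyl]-2-methoxyethan-1-one; 7 3,4,5-tris(benzyloxy)benzaldehyde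
Product: 10 (±)-trans-7-(allyloxy)-5-(benzyloxy)-3-methoxy-2-[3,4,5-tris(benzyloxy)phenyl]chroman-4-one, via lithium enolate 8 (not isolated), via lithium aldolate 9 (not isolated)
Conditions: LiN(SiMe3)2 (1.0 equiv), THF, −78 °C; 7, −78 °C; DMPU, −78 → 40 °C; pH 7 buffer
Reagents that add atoms: none
Why: Proposed new method: LiN(SiMe3)2 should convert 6 into the methoxy-chelated lithium Z-enolate 8, which adds to aldehyde 7 (aldol addition, C2–C3), and on warming the alkoxide O1 of aldolate 9 should attack C8a and expel fluoride through a Meisenheimer adduct whose charge runs over C4a into the C4 carbonyl (intramolecular SNAr, O1–C8a); the closest known reaction types are lithium-enolate aldol additions of alpha-alkoxy aryl ketones, the base-induced cyclisation of 1-(2-halophenyl)-1,3-diketones to chromones and tandem Michael–SNAr annulations of 2-fluoroaryl ketones. Ring C closes by a formally 6-endo-trig addition to the C8a=C4a–C4=O unit (a vinylogous acyl fluoride) followed by elimination, and no other ring size is within reach because O4 could only form a four-membered ring. The step needs arylation of the alkoxide to win over dehydration, retro-aldol drift and intermolecular substitution: in an aprotic medium with one equivalent of base the oxide cannot leave as it does in a Claisen–Schmidt condensation, retro-aldol is reversible whereas loss of LiF is not, and only one C–F bond is left, ortho to the carbonyl and meta to O5 and O7, which therefore feed no electrons to the carbons that carry the negative charge. C2 and C3 arise as a racemate; the chair aldol transition state should favour the syn aldolate, but C3 is alpha to C4=O and is expected to settle as the 2,3-trans isomer. Neither centre is relied on, since C3 is erased in step 5 and C2 becomes labile there and is fixed in step 6.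

Step 5
Reactants: 10 (±)-trans-7-(allyloxy)-5-(benzyloxy)-3-methoxy-2-[3,4,5-tris(benzyloxy)phenyl]chroman-4-one
Product: 12 (±)-7-(allyloxy)-5-(benzyloxy)-2-[3,4,5-tris(benzyloxy)phenyl]chroman-3-one, via flavan-4-ol 11 (not isolated)
Conditions: NaBH4, THF–MeOH, 0 °C; aqueous work-up; crude 11, 0.5 M HCl, THF–H2O (0.01 M), rt, N2
Reagents that add atoms: water (O)
Why: Borohydride 1,2-reduction followed by a pinacol-type 1,2-carbonyl transposition, in which acid ionises the C4 alcohol (cation stabilised by O5, O7 and O1), a hydride shift or loss of H3 gives the C3 methyl oxocarbenium ion or enol ether, and hydrolysis releases methanol, so that the helper oxygen at C4 leaves and the C3 and C4 stereocentres vanish.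

Step 6
Reactants: 12 (±)-7-(allyloxy)-5-(benzyloxy)-2-[3,4,5-tris(benzyloxy)phenyl]chroman-3-one
Product: 13 (2R,3R)-7-(allyloxy)-5-(benzyloxy)-2-[3,4,5-tris(benzyloxy)phenyl]chroman-3-ol
Conditions: H2 (20 atm), RuCl2[(S)-xylbinap][(S)-daipen] (1 mol %), KOtBu (10 mol %), iPrOH–toluene, 25 °C
Reagents that add atoms: none
Why: Noyori asymmetric hydrogenation under dynamic kinetic resolution, in which KOtBu racemises C2 (alpha to the ketone, benzylic and oxygen-substituted) through the enolate faster than reduction, the catalyst takes the (2R)-ketone preferentially and delivers hydride to C3 from the face opposite the C2 aryl group, setting (2R,3R)-cis as with 2-aryl- and 2-alkoxycyclohexanones, while this catalyst type leaves the C=C bond and the benzyl ethers alone.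

Step 7
Reactants: 13 (2R,3R)-7-(allyloxy)-5-(benzyloxy)-2-[3,4,5-tris(benzyloxy)phenyl]chroman-3-ol
Product: 14 (2R,3R)-5-(benzyloxy)-2-[3,4,5-tris(benzyloxy)phenyl]chroman-3,7-diol
Conditions: Pd(PPh3)4 (5 mol %), morpholine, THF, rt
Reagents that add atoms: none
Why: Tsuji–Trost deallylation, in which zerovalent palladium ionises the aryl allyl ether and morpholine takes up the allyl group under neutral conditions that touch neither C2, C3 nor the benzyl ethers.

Step 8
Reactants: 15 3,4,5-tris(benzyloxy)benzoic acid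
Product: 16 3,4,5-tris(benzyloxy)benzoyl chloride
Conditions: (COCl)2, DMF (cat.), CH2Cl2, 0 °C → rt
Reagents that add atoms: oxalyl chloride (O=C(Cl)C(=O)Cl)
Why: Acid chloride formation through Vilsmeier-type activation, which is mild enough for aryl benzyl ethers.

Step 9
Reactants: 14 (2R,3R)-5-(benzyloxy)-2-[3,4,5-tris(benzyloxy)phenyl]chroman-3,7-diol; 16 3,4,5-tris(benzyloxy)benzoyl chloride
Product: 17 (2R,3R)-5-(benzyloxy)-3-hydroxy-2-[3,4,5-tris(benzyloxy)phenyl]chroman-7-yl 3,4,5-tris(benzyloxy)benzoate
Conditions: 16 (1.05 equiv), Et3N, CH2Cl2, 0 °C (no DMAP)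
Reagents that add atoms: none
Why: Chemoselective O-acylation (Einhorn-type) of the only phenol, whose O7–H is far more acidic than the axial secondary O3–H crowded by the cis C2 aryl group, which without an acyl-transfer catalyst should react much more slowly.

Step 10
Reactants: 17 (2R,3R)-5-(benzyloxy)-3-hydroxy-2-[3,4,5-tris(benzyloxy)phenyl]chroman-7-yl 3,4,5-tris(benzyloxy)benzoate
Product: 18 epigallocatechin 7-O-gallate
Conditions: H2 (1 atm), Pd(OH)2/C, THF–MeOH, rt
Reagents that add atoms: none
Why: Catalytic hydrogenolysis of all seven aryl benzyl ethers under neutral conditions, which should spare the aryl ester and the C2–O1 bond and touch no stereocentre.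

**Compound list**
1 | 3,5-difluorophenol | Oc1cc(F)cc(F)c1 | starting material
2 | 1-(allyloxy)-3,5-difluorobenzene | C=CCOc1cc(F)cc(F)c1 | intermediate
3 | N,2-dimethoxy-N-methylacetamide | COCC(=O)N(C)OC | starting material
4 | [4-(allyloxy)-2,6-difluorophenyl]lithium | [Li]c1c(F)cc(OCC=C)cc1F | intermediate
5 | 1-[4-(allyloxy)-2,6-difluorophenyl]-2-methoxyethan-1-one | COCC(=O)c1c(F)cc(OCC=C)cc1F | intermediate
6 | 1-[4-(allyloxy)-2-(benzyloxy)-6-fluorophenyl]-2-methoxyethan-1-one | COCC(=O)c1c(F)cc(OCC=C)cc1OCc1ccccc1 | intermediate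
7 | 3,4,5-tris(benzyloxy)benzaldehyde | O=Cc1cc(OCc2ccccc2)c(OCc2ccccc2)c(OCc2ccccc2)c1 | starting material
8 | lithium (Z)-enolate of 6 | CO/C=C(\O[Li])c1c(F)cc(OCC=C)cc1OCc1ccccc1 | intermediate
9 | lithium aldolate from 8 and 7 (diastereomer mixture, racemic) | COC(C(=O)c1c(F)cc(OCC=C)cc1OCc1ccccc1)C(O[Li])c1cc(OCc2ccccc2)c(OCc2ccccc2)c(OCc2ccccc2)c1 | intermediate
10 | (±)-trans-7-(allyloxy)-5-(benzyloxy)-3-methoxy-2-[3,4,5-tris(benzyloxy)phenyl]chroman-4-one | CO[C@@H]1[C@@H](c2cc(OCc3ccccc3)c(OCc3ccccc3)c(OCc3ccccc3)c2)Oc2cc(OCC=C)cc(OCc3ccccc3)c2C1=O | intermediate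
11 | (±)-2,3-trans-7-(allyloxy)-5-(benzyloxy)-3-methoxy-2-[3,4,5-tris(benzyloxy)phenyl]chroman-4-ol (C4 epimers) | CO[C@@H]1[C@@H](c2cc(OCc3ccccc3)c(OCc3ccccc3)c(OCc3ccccc3)c2)Oc2cc(OCC=C)cc(OCc3ccccc3)c2C1O | intermediate
12 | (±)-7-(allyloxy)-5-(benzyloxy)-2-[3,4,5-tris(benzyloxy)phenyl]chroman-3-one | O=C1Cc2c(OCc3ccccc3)cc(OCC=C)cc2OC1c1cc(OCc2ccccc2)c(OCc2ccccc2)c(OCc2ccccc2)c1 | intermediate
13 | (2R,3R)-7-(allyloxy)-5-(benzyloxy)-2-[3,4,5-tris(benzyloxy)phenyl]chroman-3-ol | C=CCOc1cc(OCc3ccccc3)c2c(c1)O[C@H](c1cc(OCc3ccccc3)c(OCc3ccccc3)c(OCc3ccccc3)c1)[C@H](O)C2 | intermediate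
14 | (2R,3R)-5-(benzyloxy)-2-[3,4,5-tris(benzyloxy)phenyl]chroman-3,7-diol | Oc1cc(OCc3ccccc3)c2c(c1)O[C@H](c1cc(OCc3ccccc3)c(OCc3ccccc3)c(OCc3ccccc3)c1)[C@H](O)C2 | intermediate
15 | 3,4,5-tris(benzyloxy)benzoic acid | O=C(O)c1cc(OCc2ccccc2)c(OCc2ccccc2)c(OCc2ccccc2)c1 | starting material
16 | 3,4,5-tris(benzyloxy)benzoyl chloride | O=C(Cl)c1cc(OCc2ccccc2)c(OCc2ccccc2)c(OCc2ccccc2)c1 | intermediate
17 | (2R,3R)-5-(benzyloxy)-3-hydroxy-2-[3,4,5-tris(benzyloxy)phenyl]chroman-7-yl 3,4,5-tris(benzyloxy)benzoate | O=C(Oc1cc(OCc3ccccc3)c2c(c1)O[C@H](c1cc(OCc3ccccc3)c(OCc3ccccc3)c(OCc3ccccc3)c1)[C@H](O)C2)c1cc(OCc2ccccc2)c(OCc2ccccc2)c(OCc2ccccc2)c1 | intermediate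
18 | epigallocatechin 7-O-gallate, (2R,3R)-3,5-dihydroxy-2-(3,4,5-trihydroxyphenyl)chroman-7-yl 3,4,5-trihydroxybenzoate | O=C(Oc1cc(O)c2c(c1)O[C@H](c1cc(O)c(O)c(O)c1)[C@H](O)C2)c1cc(O)c(O)c(O)c1 | target

Total step count: 10. Longest linear sequence: 9 (steps 1–7, 9 and 10).

**Steps most likely to fail**

Step 4 (Proposed new method). The lithium alkoxide may arylate too slowly. Retro-aldol drift, hydride transfer between aldolate and aldehyde, or base-induced opening of the product ring could then take over.
- The fallback reverses the polarity of the ring closure and uses the classical flavanone sequence. It sets out from 6.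
- KOH in DMSO–H2O exchanges the activated fluorine for hydroxyl, giving 1-[4-(allyloxy)-2-(benzyloxy)-6-hydroxyphenyl]-2-methoxyethan-1-one F1.
- Claisen–Schmidt condensation of F1 with 7 (KOH, EtOH) gives the (Z)-alpha-methoxychalcone F2.
- Oxa-Michael ring closure (NaOAc, EtOH, reflux) comes back to the route at 10.

Step 6. Racemisation at C2 may not outrun reduction. The catalyst may also discriminate poorly between the two sp3 flanks of the ketone, which would erode the enantiomeric purity, and the allyl ether might isomerise.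
- The fallback replaces catalyst control by substrate control plus classical resolution. It sets out from 12.
- LiBH(s-Bu)3 in THF at −78 °C delivers hydride anti to the C2 aryl group and gives the racemic cis alcohol F4.
- Esterification with (S)-O-methylmandelic acid (DCC, DMAP) gives the (2R,3R) O-methylmandelate F5 and the (2S,3S) O-methylmandelate F6, which are separated by chromatography or crystallisation.
- LiOH in THF–H2O cleaves F5 and comes back to the route at 13.

Step 5. The C4 cation may be captured intermolecularly by the electron-rich ring A of a second molecule (oligomerisation). Hydride transfer between cation and enol ether (disproportionation) is the other danger.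
- The fallback avoids a free cation in acid. It sets out from 11, isolated this time.
- Syn-elimination with the Burgess reagent (toluene, 50 °C, neutral) gives the methyl enol ether 7-(allyloxy)-5-(benzyloxy)-3-methoxy-2-[3,4,5-tris(benzyloxy)phenyl]-2H-chromene F3.
- F3 is hydrolysed with oxalic acid on wet silica gel and comes back to the route at 12.

**Further compounds**
F1 | step 4 | 1-[4-(allyloxy)-2-(benzyloxy)-6-hydroxyphenyl]-2-methoxyethan-1-one | COCC(=O)c1c(O)cc(OCC=C)cc1OCc1ccccc1
F2 | step 4 | (Z)-1-[4-(allyloxy)-2-(benzyloxy)-6-hydroxyphenyl]-2-methoxy-3-[3,4,5-tris(benzyloxy)phenyl]prop-2-en-1-one | CO/C(=C\c1cc(OCc2ccccc2)c(OCc2ccccc2)c(OCc2ccccc2)c1)C(=O)c1c(O)cc(OCC=C)cc1OCc1ccccc1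
F3 | step 5 | (±)-7-(allyloxy)-5-(benzyloxy)-3-methoxy-2-[3,4,5-tris(benzyloxy)phenyl]-2H-chromene | COC1=Cc2c(OCc3ccccc3)cc(OCC=C)cc2OC1c1cc(OCc2ccccc2)c(OCc2ccccc2)c(OCc2ccccc2)c1
F4 | step 6 | (±)-cis-7-(allyloxy)-5-(benzyloxy)-2-[3,4,5-tris(benzyloxy)phenyl]chroman-3-ol (both enantiomers written) | C=CCOc1cc(OCc3ccccc3)c2c(c1)O[C@H](c1cc(OCc3ccccc3)c(OCc3ccccc3)c(OCc3ccccc3)c1)[C@H](O)C2.C=CCOc1cc(OCc3ccccc3)c2c(c1)O[C@@H](c1cc(OCc3ccccc3)c(OCc3ccccc3)c(OCc3ccccc3)c1)[C@@H](O)C2
F5 | step 6 | (2R,3R)-7-(allyloxy)-5-(benzyloxy)-2-[3,4,5-tris(benzyloxy)phenyl]chroman-3-yl (S)-2-methoxy-2-phenylacetate | C=CCOc1cc(OCc3ccccc3)c2c(c1)O[C@H](c1cc(OCc3ccccc3)c(OCc3ccccc3)c(OCc3ccccc3)c1)[C@H](OC(=O)[C@@H](OC)c1ccccc1)C2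
F6 | step 6 | (2S,3S)-7-(allyloxy)-5-(benzyloxy)-2-[3,4,5-tris(benzyloxy)phenyl]chroman-3-yl (S)-2-methoxy-2-phenylacetate | C=CCOc1cc(OCc3ccccc3)c2c(c1)O[C@@H](c1cc(OCc3ccccc3)c(OCc3ccccc3)c(OCc3ccccc3)c1)[C@@H](OC(=O)[C@@H](OC)c1ccccc1)C2
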